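**Retrosynthetic overview**
- The target is a fully substituted pyrrole: N1–H, C2 with CO2Me, C3 and C4 each with an indol-3-yl group, C5 with acetyl. The last operation unmasks the C5 acetyl group from a dimethyl ketal.
- The pyrrole is cut at C3–C4 and N1–C5 (Piloty–Robinson) to a mixed ketazine. The strategy rests on the fact that each half (C2–C3 with the ester, C5–C4 with the masked acetyl) is a ketone whose only enolisable α-carbon is its indol-3-ylmethyl CH2, so the halves can be joined N-to-N first and C-to-C afterwards.
- The azine is built in two stages: the hydrazone of the hindered, ester-free ketal ketone is condensed with methyl indole-3-pyruvate.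
- The ketal ketone comes from methyl indole-3-acetate by crossed Claisen condensation with methyl 2,2-dimethoxypropanoate and Krapcho dealkoxycarbonylation. The α-keto ester comes from indole-3-pyruvic acid by O-methylation.
- Ring order: both indoles are bought; the pyrrole is the only ring formed (step 6).

Key step: step 6

Assumption: the C=N geometries of 9 and 10 are drawn with the bulkier group anti to the N–N bond and are erased by tautomerisation in step 6; 2 is drawn as its keto form although the enol is also present, and 10 may sit partly as the ene-hydrazine tautomer of its ester arm.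

**Step 1**
Reactants: 1 indole-3-pyruvic acid
Product: 2 methyl indole-3-pyruvate (methyl 3-(1H-indol-3-yl)-2-oxopropanoate)
Conditions: DBU (1.0 equiv), MeI (1.1 equiv), DMF, 0 °C to rt, Ar
Reagents that add atoms: iodomethane, CI
Why: Carboxylate O-alkylation (SN2): one equivalent of amidine base ionises only the carboxylic acid, the most acidic site, so the methyl group should go to the carboxylate and not to the enol oxygen, the benzylic carbon or the indole nitrogen.

**Step 2**
Reactants: 3 methyl indole-3-acetate; 4 methyl 2,2-dimethoxypropanoate
Product: 6 methyl 2-(1H-indol-3-yl)-4,4-dimethoxy-3-oxopentanoate, via dilithio ester enolate 5 (not isolated)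
Conditions: LiN(iPr)2 (LDA, 3.2 equiv), THF, −78 °C; then 4 (1.3 equiv), −78 to 0 °C; AcOH quench
Reagents that add atoms: none
Why: Crossed Claisen condensation: 4 has no α-hydrogen and can act only as acyl donor, the preformed N,C-dianion 5 leaves no neutral 3 for self-condensation, and the racemic, labile CH centre of 6 needs no control because step 3 removes it.

**Step 3**
Reactants: 6 methyl 2-(1H-indol-3-yl)-4,4-dimethoxy-3-oxopentanoate
Product: 7 1-(1H-indol-3-yl)-3,3-dimethoxybutan-2-one
Conditions: LiCl (2 equiv), H2O (2 equiv), DMSO, 130 °C
Reagents that add atoms: none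
Why: Krapcho dealkoxycarbonylation: chloride demethylates the ester and the β-keto carboxylate loses CO2 under neutral conditions that should leave the dimethyl ketal and the free indole untouched.

**Step 4**
Reactants: 7 1-(1H-indol-3-yl)-3,3-dimethoxybutan-2-one; 8 hydrazine hydrate
Product: 9 3-[(2E)-2-hydrazinylidene-3,3-dimethoxybutyl]-1H-indole (hydrazone of 7)
Conditions: N2H4·H2O (10 equiv), EtOH, 78 °C
Reagents that add atoms: hydrazine hydrate (compound 8), NN.O
Why: Hydrazone formation by condensation: the alkoxy-activated ketone should condense with hydrazine, while the large excess and the neopentyl-like hindrance suppress the symmetric azine and the basic medium preserves the ketal.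

**Step 5**
Reactants: 9 hydrazone of 7; 2 methyl indole-3-pyruvate
Product: 10 methyl (2E)-2-{(2E)-[1-(1H-indol-3-yl)-3,3-dimethoxybutan-2-ylidene]hydrazinylidene}-3-(1H-indol-3-yl)propanoate (mixed azine)
Conditions: AcOH (5 mol %), 4 Å molecular sieves, CH2Cl2, rt
Reagents that add atoms: none
Why: Azine formation by condensation of an N-unsubstituted hydrazone with a ketone: the α-keto ester carbonyl of 2 is strongly electrophilic, the hindered hydrazone 9 should not disproportionate, and the sieves remove the water that would allow azine exchange, so the crossed azine is expected.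

**Step 6**
Reactants: 10 mixed azine
Product: 14 methyl 5-(1,1-dimethoxyethyl)-3,4-di(1H-indol-3-yl)-1H-pyrrole-2-carboxylate, via bis(ene-hydrazine) 11 (not isolated), via 1,4-diimine 12 (not isolated), via aminopyrroline 13 (not isolated)
Conditions: pyridine hydrochloride (3 equiv), pyridine, 110 °C, Ar; aq NaHCO3 work-up
Reagents that add atoms: none
Why: Piloty–Robinson pyrrole synthesis: the pyridine/pyridinium chloride buffer shifts both C=N bonds of 10 toward the only α-hydrogens available, the two indol-3-ylmethyl CH2 groups (the other α-positions are the ester carbon and the fully substituted ketal carbon), to give the N,N'-divinylhydrazine 11. An N-protonated [3,3]-sigmatropic (3,4-diaza-Cope) shift through a six-membered chair array then forms the C3–C4 bond between the two indolyl-bearing carbons while the N–N bond breaks, so the hydrazine supplies the oxidation level and the indoles never meet an external oxidant. In the resulting 1,4-diimine 12 the ester arm relaxes to the conjugated enamine, whose nitrogen adds to the protonated ketal-side ketimine carbon in a 5-exo-trig closure (N1–C5) to aminal 13 (attack in the opposite sense would lead to the same ring), and loss of NH3, trapped as NH4Cl, with a proton shift gives the aromatic pyrrole. The closest known reactions are the acid-mediated conversion of deoxybenzoin azine into tetraphenylpyrrole and the Fischer indolisation of α-keto ester arylhydrazones, for which a buffered pyridinium medium of this kind is used when acid-labile groups are present. The CH stereocentres of 12 and 13 arise without control and all become sp2 on aromatisation, so no stereocentre has to be set. The step needs crossed rather than homo coupling and a [3,3] shift that outruns Mannich-type closure of a mono-ene-hydrazine to a pyrazoline: the first is secured because the shift is intramolecular within the preformed mixed azine in a water-free medium, the second because the more acidic ester arm should tautomerise first and leave only the hindered ketal-flanked C=N as an electrophile.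

**Step 7**
Reactants: 14 methyl 5-(1,1-dimethoxyethyl)-3,4-di(1H-indol-3-yl)-1H-pyrrole-2-carboxylate
Product: 15 methyl 5-acetyl-3,4-di(1H-indol-3-yl)-1H-pyrrole-2-carboxylate (CNP0281950.0)
Conditions: 1 M aq HCl, THF, 0 °C to rt
Reagents that add atoms: water, O
Why: Acid-catalysed ketal hydrolysis: the ketal carbon sits on the pyrrole α-position, so the oxocarbenium ion forms easily and dilute acid at room temperature should suffice, conditions that 3-substituted indoles and the methyl ester tolerate.

**Compound list**
1 | indole-3-pyruvic acid (3-(1H-indol-3-yl)-2-oxopropanoic acid) | O=C(O)C(=O)Cc1c[nH]c2ccccc12 | starting material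
2 | methyl indole-3-pyruvate (methyl 3-(1H-indol-3-yl)-2-oxopropanoate) | COC(=O)C(=O)Cc1c[nH]c2ccccc12 | intermediate
3 | methyl indole-3-acetate | COC(=O)Cc1c[nH]c2ccccc12 | starting material
4 | methyl 2,2-dimethoxypropanoate | COC(=O)C(C)(OC)OC | starting material
5 | dilithio N,C-dianion (ester enolate) of methyl indole-3-acetate, enolate geometry undefined | [Li+].[Li+].COC([O-])=Cc1c[n-]c2ccccc12 | intermediate (not isolated)
6 | methyl 2-(1H-indol-3-yl)-4,4-dimethoxy-3-oxopentanoate, racemic | COC(=O)C(c1c[nH]c2ccccc12)C(=O)C(C)(OC)OC | intermediate
7 | 1-(1H-indol-3-yl)-3,3-dimethoxybutan-2-one | CC(OC)(OC)C(=O)Cc1c[nH]c2ccccc12 | intermediate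
8 | hydrazine hydrate | NN.O | starting material
9 | 3-[(2E)-2-hydrazinylidene-3,3-dimethoxybutyl]-1H-indole | CC(OC)(OC)/C(Cc1c[nH]c2ccccc12)=N/N | intermediate
10 | methyl (2E)-2-{(2E)-[1-(1H-indol-3-yl)-3,3-dimethoxybutan-2-ylidene]hydrazinylidene}-3-(1H-indol-3-yl)propanoate | COC(=O)/C(Cc1c[nH]c2ccccc12)=N/N=C(\Cc1c[nH]c2ccccc12)C(C)(OC)OC | intermediate
11 | methyl 2-{2-[1-(1H-indol-3-yl)-3,3-dimethoxybut-1-en-2-yl]hydrazinyl}-3-(1H-indol-3-yl)prop-2-enoate, C=C geometries undefined | COC(=O)C(=Cc1c[nH]c2ccccc12)NNC(=Cc1c[nH]c2ccccc12)C(C)(OC)OC | intermediate (not isolated)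
12 | methyl 2,5-diimino-3,4-di(1H-indol-3-yl)-6,6-dimethoxyheptanoate, diastereomer mixture | COC(=O)C(=N)C(c1c[nH]c2ccccc12)C(c1c[nH]c2ccccc12)C(=N)C(C)(OC)OC | intermediate (not isolated)
13 | methyl 5-amino-5-(1,1-dimethoxyethyl)-3,4-di(1H-indol-3-yl)-4,5-dihydro-1H-pyrrole-2-carboxylate, diastereomer mixture | COC(=O)C1=C(c2c[nH]c3ccccc23)C(c2c[nH]c3ccccc23)C(N)(C(C)(OC)OC)N1 | intermediate (not isolated)
14 | methyl 5-(1,1-dimethoxyethyl)-3,4-di(1H-indol-3-yl)-1H-pyrrole-2-carboxylate | COC(=O)c1[nH]c(C(C)(OC)OC)c(-c2c[nH]c3ccccc23)c1-c1c[nH]c2ccccc12 | intermediate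
15 | methyl 5-acetyl-3,4-di(1H-indol-3-yl)-1H-pyrrole-2-carboxylate | COC(=O)c1[nH]c(C(C)=O)c(-c2c[nH]c3ccccc23)c1-c1c[nH]c2ccccc12 | target

**Step count and risks**
Total steps: 7. Longest linear sequence: 6 steps (steps 2, 3, 4, 5, 6, 7 from methyl indole-3-acetate); step 1 is a one-step branch that joins at step 5.

Steps most likely to fail:

1. Step 6 (key step). The ketal arm may tautomerise too slowly for the [3,3] shift to start. A mono-ene-hydrazine may instead close onto the remaining C=N in a Mannich-type cyclisation to a pyrazoline. Acid-promoted azine exchange may scramble the halves into symmetric azines. Fallback, from 10 back to 14: the azine is heated with benzoyl chloride (3 equiv) in pyridine (microwave, about 170 °C). Double N-acylation should give the N,N'-dibenzoyl bis(ene-hydrazine) methyl 2-{1,2-dibenzoyl-2-[1-(1H-indol-3-yl)-3,3-dimethoxybut-1-en-2-yl]hydrazinyl}-3-(1H-indol-3-yl)prop-2-enoate F1, which has no free C=N and cannot exchange. Under the same heating it should undergo the [3,3] shift and close with loss of benzamide to the N-benzoylpyrrole methyl 1-benzoyl-5-(1,1-dimethoxyethyl)-3,4-di(1H-indol-3-yl)-1H-pyrrole-2-carboxylate F2. NaOMe in MeOH at rt should then remove the N-benzoyl group, and any benzoyl group taken up by an indole nitrogen, to rejoin the route at 14.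

2. Step 5. Acid-catalysed exchange may equilibrate the mixed azine with the symmetric azines. Condensation may also stall because 2 rests largely as its enol, or the hydrazone nitrogen may acylate on the ester. Fallback, from 9 back to 10: the hydrazone is treated with Ph3PBr2 and Et3N in CH2Cl2 to give the N-(triphenylphosphoranylidene)hydrazone of 7 (phosphazine) F3. Heating F3 with 2 in toluene should deliver 10 by an irreversible, acid-free aza-Wittig reaction on the α-keto ester carbonyl.

3. Step 2. C-acylation of the aggregated dianion by the hindered ester may be incomplete, or the indolide nitrogen may be acylated instead. Fallback, from 3 back to 7 (compound 6 and step 3 are bypassed): 3 is converted with MeNH(OMe)·HCl and iPrMgCl in THF at −20 °C into the Weinreb amide 2-(1H-indol-3-yl)-N-methoxy-N-methylacetamide F4. 1-Methoxyvinyllithium (from methyl vinyl ether and t-BuLi, 3 equiv, THF, −78 °C) should add once to give 1-(1H-indol-3-yl)-3-methoxybut-3-en-2-one F5. Acid-catalysed Markovnikov addition of MeOH to the enol ether (PPTS, MeOH, rt) should then give 7.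

**Further compounds**
F1 | step 6 | methyl 2-{1,2-dibenzoyl-2-[1-(1H-indol-3-yl)-3,3-dimethoxybut-1-en-2-yl]hydrazinyl}-3-(1H-indol-3-yl)prop-2-enoate | COC(=O)C(=Cc1c[nH]c2ccccc12)N(C(=O)c1ccccc1)N(C(=O)c1ccccc1)C(=Cc1c[nH]c2ccccc12)C(C)(OC)OC
F2 | step 6 | methyl 1-benzoyl-5-(1,1-dimethoxyethyl)-3,4-di(1H-indol-3-yl)-1H-pyrrole-2-carboxylate | COC(=O)c1n(C(=O)c2ccccc2)c(C(C)(OC)OC)c(-c2c[nH]c3ccccc23)c1-c1c[nH]c2ccccc12
F3 | step 5 | N-(triphenylphosphoranylidene)hydrazone of 1-(1H-indol-3-yl)-3,3-dimethoxybutan-2-one (E) | CC(OC)(OC)/C(Cc1c[nH]c2ccccc12)=N/N=P(c1ccccc1)(c1ccccc1)c1ccccc1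
F4 | step 2 | 2-(1H-indol-3-yl)-N-methoxy-N-methylacetamide | CON(C)C(=O)Cc1c[nH]c2ccccc12
F5 | step 2 | 1-(1H-indol-3-yl)-3-methoxybut-3-en-2-one | COC(=C)C(=O)Cc1c[nH]c2ccccc12
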